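## The problem

Target **21** is a daucane: a cyclopentane trans-fused to a cycloheptene. Daucane numbering is used throughout: C1 is the quaternary ring-fusion carbon carrying CH3, C2 and C3 are CH2, C4 is C(OH)(i-Pr), C5 is the ring-fusion CH, C6 is CH–O-anisoyl, C7 is CH2, C8(CH3)=C9 is the alkene and C10 is CH–OAc; the seven-membered ring is C1, C5–C10. There are five stereocentres (1S,4R,5S,6S,10R): the C1 methyl and the C4 hydroxyl lie on one face, and H-5, O-6, O-10 and the isopropyl group on the other. C4 is a tertiary carbinol that no later step can correct, so it is best bought; once present, its hydroxyl can deliver hydride to C6 (1,3-anti) and its two substituents are the only handle on the configuration of C1. C10 can be tied to C1 if the C1–C10 bond forms in a cyclic transition state, whereas C5 is left to a protonation. The two secondary oxygens carry different esters beside a free tertiary hydroxyl, so the order of acylation matters. Three features will not survive rough treatment: the C4 oxygen is β to C6 (elimination or retro-aldol at the ketone level), the C8=C9 alkene is β,γ to C6 (conjugation at the ketone level), and the C10 ester is allylic (ionisation). The feature that makes the key step possible is that C7–C8(CH3)=C9–C10(O) is an isoprene unit oxygenated at one end, while C6(O)–C5=C1 is an alkoxycarbene carbon on a cyclopentene. The two pieces meet at C6–C7 and at C1–C10, which is a formal (4+3) cycloaddition.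

## Retrosynthesis

**Esters.** The C6–O acyl bond of **21** is cut last, giving diol acetate **20**; only the secondary C6 hydroxyl can be acylated there, since C4–OH is tertiary and C10 already carries its acetate. Putting the anisoate on last means no aryl ester has to pass through a reduction or a fluoride step.

**C6–H.** **20** comes from β-hydroxy ketone **19** by cutting the C6–H bond. A hydride delivered from the C4 hydroxyl through boron arrives on the face of O4 and gives the 1,3-anti diol; a reagent-controlled reduction would have to choose between two hindered faces without guidance. This requires the C4 hydroxyl to be free and the C10 oxygen to be capped, which fixes the sequence **19** ← **18** (C4 silyl ether) ← **17** (C10 alcohol).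

**C5–H and the C6 carbonyl.** **17** is the hydrolysis product of the C6 methyl enol ether **15**, by way of its C10 alcohol **16**. The C5–H bond is made by protonating C5=C6; the forward step must add the proton on the face of O10 and must not ionise the allylic C4–O bond. Both demands argue for a free C10 hydroxyl, a silyl ether on C4 and a weak acid.

**Key disconnection, C1–C10 and C6–C7.** **15** is cut into the alkenyl(methoxy)carbene complex **11** and the silyloxydiene **13**, joined through the cis-divinylcyclopropane **14**. No other pair of cuts removes the seven-membered ring, the quaternary C1, the C10 stereocentre and the C8=C9 alkene at once while leaving oxygen on C6 and C10. A C6–C7 cut alone (ene or aldol) or a C9–C10 cut alone leaves a fully substituted cyclopentane as the real problem. The precursors are a monocyclic carbene complex with one stereocentre and a five-carbon achiral diene. The forward reaction must cyclopropanate the terminal alkene of **13**, place the cyclopentenyl and vinyl groups cis (or let the isomers equilibrate) and choose the face of the cyclopentene anti to the C4 oxygen.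

**Carbene complex.** **11** is cut at the Cr=C6 bond and the O–CH3 bond to acid chloride **7** and Cr(CO)6 (**8**), through the dianion **9** and the acyl chromate **10**. The classical alkenyllithium route would need a vinyl halide that is several steps further away. **7** comes from acid **6** and this from enal **5** by oxidation-level changes only.

**Cyclopentene.** **5** is cut at C5=C1 (aldol condensation) to keto aldehyde **4**, the ozonolysis product of silyl ether **2** (via ozonide **3**), which is (S)-terpinen-4-ol (**1**) with its hydroxyl masked. All ten carbons of the carbene fragment and the C4 stereocentre come from **1**. Diene **13** is the dienol silyl ether of 3-methylbut-2-enal (**12**).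

## Roads not taken

**Alternative 1: ring contraction by Wolff rearrangement.** The cut is C1–C5. Irradiation of the cyclic α-diazo ketone **A1** in methanol would expel N2, C1 would migrate from C6 to C5 with retention, and the cyclopentane ester **A2** would result with C6 as the ester carbon. Its merit is real: the quaternary C1 would be set on a six-membered ring and carried over stereospecifically, which is a surer way to relate C1 to C4 than the face selection the chosen plan depends on. Its weakness is that it makes none of the seven-membered ring. C6–C7, C8=C9, C9–C10 and both carbinol centres would still have to be built from an ester and a benzyloxymethyl group, and the quaternary centre of **A1** itself needs a face-selective alkylation next to the ketone. Against the better control of C1 the chosen plan sets one step that delivers the ring, C1, C10, the alkene and oxygen at C6 and C10 together, at roughly half the step count.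

**Alternative 2: conjugate methylation–aldol on a cyclopentenone.** The cuts are C1–CH3 and C5–C6. Me3Al would add to enone **A3** under Cu(OTf)2 with a chiral phosphoramidite, and the aluminium enolate would be trapped by aldehyde **A4** to give aldol **A5**; the alkenyl iodide would later close the ring at C9–C10. This road is better in two respects: C1 is set by a catalyst rather than by a substrate bias, and C6 arrives as a carbinol with C5 fixed by the trans addition, so there is no ketone stage and no protonation at C5. Its weak points are that quaternary-forming additions to 3-substituted cyclopentenones are the least selective of their class, the aldol creates C6 without clear control, the C4 carbinol must be made by adding an isopropyl nucleophile to a hindered, enolisable ketone next to C5, and C10 must be set in the ring closure. The chosen plan answers with C4 bought as **1**, C10 set by the geometry of a pericyclic transition state, and the ring formed together with the C8=C9 alkene.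

**Alternative 3: carbonyl-ene closure at C6–C7.** Aldehyde **A6**, activated by Me2AlCl, would be attacked by the terminal CH2 of its 2-methylallyl arm with hydrogen transfer from the methyl group, closing the seven-membered ring to the 8-methylene alcohol **A7**. The end of this route is cleaner than that of the chosen plan: the C6 alcohol appears directly, the oxygens are already differentiated, and there is neither an enol ether hydrolysis nor a β,γ-unsaturated ketone. Against this, a seven-membered ene closure is less favourable than a six-membered one, the C6 configuration depends on the transition state, and the exocyclic alkene must be moved into C8=C9 and not C7=C8. Above all, **A6** already holds C1, C4, C5 and C10 on a fully substituted cyclopentane, and making it is longer than the whole of the chosen route to the bicyclic core.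

Key step: step 8

Assumption: (S)-terpinen-4-ol (**1**) is taken to be available in high enantiomeric purity; any shortfall would pass unchanged into **21**.

## Route

Step 1
Reactants: 1 (S)-terpinen-4-ol
Product: 2 (S)-triethyl[(1-isopropyl-4-methylcyclohex-3-en-1-yl)oxy]silane
Conditions: Et3SiOTf, 2,6-lutidine, CH2Cl2, 0 °C to rt
Reagents that add atoms: triethylsilyl trifluoromethanesulfonate, CC[Si](CC)(CC)OS(=O)(=O)C(F)(F)F
Why: Silylation of a tertiary alcohol with a silyl triflate; the ether keeps the carbinol from forming a lactol or undergoing retro-aldol once the ring is cleaved, and no stereocentre is touched.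

Step 2
Reactants: 2 (S)-triethyl[(1-isopropyl-4-methylcyclohex-3-en-1-yl)oxy]silane
Product: 4 (S)-3-isopropyl-6-oxo-3-(triethylsilyloxy)heptanal, via secondary ozonide 3 (not isolated)
Conditions: O3, CH2Cl2, −78 °C; then PPh3, −78 °C to rt
Reagents that add atoms: ozone, [O-][O+]=O
Why: Ozonolysis of the only alkene with reductive work-up gives the methyl ketone and the aldehyde; the silyl ether and C4 are not affected.

Step 3
Reactants: 4 (S)-3-isopropyl-6-oxo-3-(triethylsilyloxy)heptanal
Product: 5 (R)-5-isopropyl-2-methyl-5-(triethylsilyloxy)cyclopent-1-ene-1-carbaldehyde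
Conditions: piperidine (cat.), AcOH (cat.), toluene, rt to 60 °C
Reagents that add atoms: none
Why: Amine-catalysed intramolecular aldol condensation, as used for terpene-derived 1,6-keto aldehydes: the enamine of the aldehyde adds 5-exo to the methyl ketone and the new tertiary hydroxyl, which is more easily protonated than the silyl ether, is lost to give the conjugated tetrasubstituted enal.

Step 4
Reactants: 5 (R)-5-isopropyl-2-methyl-5-(triethylsilyloxy)cyclopent-1-ene-1-carbaldehyde
Product: 6 (R)-5-isopropyl-2-methyl-5-(triethylsilyloxy)cyclopent-1-ene-1-carboxylic acid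
Conditions: NaClO2, NaH2PO4, 2-methylbut-2-ene, t-BuOH–H2O, 0 °C to rt
Reagents that add atoms: sodium chlorite, [Na+].[O-]Cl=O
Why: Pinnick oxidation, which tolerates hindered conjugated aldehydes and, with the hypochlorite scavenger, the alkene and the tertiary silyl ether.

Step 5
Reactants: 6 (R)-5-isopropyl-2-methyl-5-(triethylsilyloxy)cyclopent-1-ene-1-carboxylic acid
Product: 7 (R)-5-isopropyl-2-methyl-5-(triethylsilyloxy)cyclopent-1-ene-1-carbonyl chloride
Conditions: 1-chloro-N,N,2-trimethylprop-1-en-1-amine, CH2Cl2, 0 °C to rt
Reagents that add atoms: 1-chloro-N,N,2-trimethylprop-1-en-1-amine (Ghosez reagent), CC(C)=C(Cl)N(C)C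
Why: Acid chloride formation with the α-chloroenamine under neutral conditions; no HCl is set free, so the allylic tertiary silyl ether is not at risk.

Step 6
Reactants: 7 (R)-5-isopropyl-2-methyl-5-(triethylsilyloxy)cyclopent-1-ene-1-carbonyl chloride; 8 chromium hexacarbonyl Cr(CO)6
Product: 11 pentacarbonyl{methoxy[(R)-5-isopropyl-2-methyl-5-(triethylsilyloxy)cyclopent-1-en-1-yl]methylidene}chromium, via disodium pentacarbonylchromate 9 (not isolated), via sodium acylpentacarbonylchromate 10 (not isolated)
Conditions: 8, NaC10H8 (2 equiv), THF, −78 °C; add 7, −78 to 0 °C; then Me3OBF4, CH2Cl2, 0 °C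
Reagents that add atoms: trimethyloxonium tetrafluoroborate, C[O+](C)C.F[B-](F)(F)F
Why: Acylation of Na2Cr(CO)5 by an acid chloride followed by O-methylation of the acyl chromate is the established entry to alkoxycarbene complexes of zerovalent chromium when the organolithium is not at hand; the stereocentre is a spectator.

Step 7
Reactants: 12 3-methylbut-2-enal
Product: 13 (E)-1-(trimethylsilyloxy)-3-methylbuta-1,3-diene
Conditions: Me3SiOTf, Et3N, Et2O, 0 °C to rt; distillation
Reagents that add atoms: trimethylsilyl trifluoromethanesulfonate, C[Si](C)(C)OS(=O)(=O)C(F)(F)F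
Why: Soft γ-enolisation of an enal (O-silylation, then loss of a γ-methyl proton) gives the dienol silyl ether, mainly as the E isomer from the s-trans enal.

Step 8
Reactants: 11 pentacarbonyl{methoxy[(R)-5-isopropyl-2-methyl-5-(triethylsilyloxy)cyclopent-1-en-1-yl]methylidene}chromium; 13 (E)-1-(trimethylsilyloxy)-3-methylbuta-1,3-diene
Product: 15 (1S,4R,10R)-6-methoxy-4-(triethylsilyloxy)-10-(trimethylsilyloxy)dauca-5,8-diene, via cis-divinylcyclopropane 14 (not isolated)
Conditions: 13 (excess), toluene, 80 °C, CO (1 atm)
Reagents that add atoms: none
Why: The terminal CH2 of 13 (C7, the vinylogous enol-ether carbon) adds to the electrophilic carbene carbon C6 of the zerovalent chromium complex and the chain closes at C8 to the three-membered ring of 14, a formal [2+1] cyclopropanation. 14 then undergoes a [3,3] Cope rearrangement through a boat transition state that forms C1–C10 and breaks C6–C8, so the seven-membered ring is closed at C1–C10 by ring expansion of the cyclopropane. The closest known reaction type is the cyclopropanation–Cope (formal 4+3) reaction of alkenyl(alkoxy)carbene chromium complexes with silyloxydienes. C10 is set against C1 by the boat geometry and the E enol ether, which place the silyloxy group trans to the C1 methyl. C1 is set against C4 by the way the boat sits on the cyclopentene: the C4 substituent on the reacting face meets C8 and the other lies 1,3-syn to the C6 oxygen, so the compact C4 oxygen should take the place beside O6 and the isopropyl group the roomier place under C8, which makes C10 add cis to isopropyl as required. Trans-cyclopropanes and the cis isomer of the wrong face are expected to re-enter through reversible homolysis of the donor- and vinyl-substituted C6–C8 bond at 80 °C, so the selection is made at the Cope stage. The step needs cyclopropanation of the terminal alkene in preference to Diels–Alder addition and to metathesis: the tetrasubstituted C5=C1 alkene is no dienophile, and the CO atmosphere suppresses metathesis and returns chromium as Cr(CO)6.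

Step 9
Reactants: 15 (1S,4R,10R)-6-methoxy-4-(triethylsilyloxy)-10-(trimethylsilyloxy)dauca-5,8-diene
Product: 17 (1S,4R,5R,10R)-10-hydroxy-4-(triethylsilyloxy)dauc-8-en-6-one, via C10 alcohol 16 (not isolated)
Conditions: K2CO3 (cat.), MeOH, 0 °C; then AcOH–THF–H2O, 25–40 °C
Reagents that add atoms: water, O
Why: Methanolysis frees the C10 hydroxyl, then general-acid hydrolysis of the enol ether protonates C5; the hydroxyl sits about 3 Å above C5 on the face that must take the proton and should assist it by hydrogen bonding, while the other face is flanked by the C1 methyl and the C4 silyl ether, giving the trans-fused ketone. A weak acid is chosen because C-protonation of an enol ether is general-acid catalysed whereas ionisation of the allylic C4–O bond needs strong acid; the tertiary triethylsilyl ether should survive.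

Step 10
Reactants: 17 (1S,4R,5R,10R)-10-hydroxy-4-(triethylsilyloxy)dauc-8-en-6-one
Product: 18 (1S,4R,5R,10R)-6-oxo-4-(triethylsilyloxy)dauc-8-en-10-yl acetate
Conditions: Ac2O, pyridine, DMAP (cat.), CH2Cl2, 0 °C
Reagents that add atoms: acetic anhydride, CC(=O)OC(C)=O
Why: DMAP-catalysed acetylation of the only free hydroxyl; it is run cold and briefly with a weak base so that the β,γ-unsaturated ketone is not conjugated and the β-silyloxy group is not eliminated.

Step 11
Reactants: 18 (1S,4R,5R,10R)-6-oxo-4-(triethylsilyloxy)dauc-8-en-10-yl acetate
Product: 19 (1S,4R,5R,10R)-4-hydroxy-6-oxodauc-8-en-10-yl acetate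
Conditions: HF·pyridine, pyridine, THF, 0 °C to rt
Reagents that add atoms: none
Why: Fluoride cleavage of the triethylsilyl ether under buffered, non-basic conditions; basic fluoride is avoided because a β-oxygenated ketone would eliminate or undergo retro-aldol.

Step 12
Reactants: 19 (1S,4R,5R,10R)-4-hydroxy-6-oxodauc-8-en-10-yl acetate
Product: 20 (1S,4R,5S,6S,10R)-4,6-dihydroxydauc-8-en-10-yl acetate
Conditions: Me4NBH(OAc)3, AcOH–MeCN, −20 °C to rt
Reagents that add atoms: none
Why: Evans–Saksena reduction: the C4 hydroxyl exchanges onto boron and delivers hydride intramolecularly to C6 from the face of O4, which gives the 1,3-anti diol with the C6 oxygen cis to H-5; the acetate and the alkene are inert to this reagent.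

Step 13
Reactants: 20 (1S,4R,5S,6S,10R)-4,6-dihydroxydauc-8-en-10-yl acetate
Product: 21 (1S,4R,5S,6S,10R)-10-acetoxy-4-hydroxydauc-8-en-6-yl 4-methoxybenzoate
Conditions: 4-methoxybenzoyl chloride, DMAP, Et3N, CH2Cl2, rt to 40 °C
Reagents that add atoms: 4-methoxybenzoyl chloride, COc1ccc(C(Cl)=O)cc1
Why: DMAP-catalysed acylation of the secondary C6 hydroxyl; the tertiary C4 hydroxyl does not react under these conditions and no stereocentre is involved.

## Compound list

1 | (S)-terpinen-4-ol | CC1=CC[C@](O)(C(C)C)CC1 | starting material
2 | (S)-triethyl[(1-isopropyl-4-methylcyclohex-3-en-1-yl)oxy]silane | CC1=CC[C@](O[Si](CC)(CC)CC)(C(C)C)CC1 | intermediate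
3 | secondary ozonide (1,2,4-trioxolane) of 2, mixture at the two acetal carbons | CC12CC[C@@](O[Si](CC)(CC)CC)(C(C)C)CC(OO1)O2 | intermediate (not isolated)
4 | (S)-3-isopropyl-6-oxo-3-(triethylsilyloxy)heptanal | CC(=O)CC[C@@](O[Si](CC)(CC)CC)(C(C)C)CC=O | intermediate
5 | (R)-5-isopropyl-2-methyl-5-(triethylsilyloxy)cyclopent-1-ene-1-carbaldehyde | O=CC1=C(C)CC[C@@]1(O[Si](CC)(CC)CC)C(C)C | intermediate
6 | (R)-5-isopropyl-2-methyl-5-(triethylsilyloxy)cyclopent-1-ene-1-carboxylic acid | OC(=O)C1=C(C)CC[C@@]1(O[Si](CC)(CC)CC)C(C)C | intermediate
7 | (R)-5-isopropyl-2-methyl-5-(triethylsilyloxy)cyclopent-1-ene-1-carbonyl chloride | ClC(=O)C1=C(C)CC[C@@]1(O[Si](CC)(CC)CC)C(C)C | intermediate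
8 | chromium hexacarbonyl, Cr(CO)6 | [C-]#[O+].[C-]#[O+].[C-]#[O+].[C-]#[O+].[C-]#[O+].[C-]#[O+].[Cr] | starting material
9 | disodium pentacarbonylchromate, Na2Cr(CO)5 | [Na+].[Na+].O=C=[Cr-2](=C=O)(=C=O)(=C=O)=C=O | intermediate (not isolated)
10 | sodium pentacarbonyl[(R)-5-isopropyl-2-methyl-5-(triethylsilyloxy)cyclopent-1-ene-1-carbonyl]chromate | [Na+].[O-]C(=[Cr](=C=O)(=C=O)(=C=O)(=C=O)=C=O)C1=C(C)CC[C@@]1(O[Si](CC)(CC)CC)C(C)C | intermediate (not isolated)
11 | pentacarbonyl{methoxy[(R)-5-isopropyl-2-methyl-5-(triethylsilyloxy)cyclopent-1-en-1-yl]methylidene}chromium | COC(=[Cr](=C=O)(=C=O)(=C=O)(=C=O)=C=O)C1=C(C)CC[C@@]1(O[Si](CC)(CC)CC)C(C)C | intermediate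
12 | 3-methylbut-2-enal | CC(C)=CC=O | starting material
13 | (E)-1-(trimethylsilyloxy)-3-methylbuta-1,3-diene | C=C(C)/C=C/O[Si](C)(C)C | intermediate
14 | (1S,2R)-1-methoxy-2-methyl-1-[(R)-5-isopropyl-2-methyl-5-(triethylsilyloxy)cyclopent-1-en-1-yl]-2-[(E)-2-(trimethylsilyloxy)vinyl]cyclopropane (cyclopentenyl and silyloxyvinyl cis) | CO[C@@]1(C2=C(C)CC[C@@]2(O[Si](CC)(CC)CC)C(C)C)C[C@]1(C)/C=C/O[Si](C)(C)C | intermediate (not isolated)
15 | (1S,4R,10R)-6-methoxy-4-(triethylsilyloxy)-10-(trimethylsilyloxy)dauca-5,8-diene | COC1=C2[C@](O[Si](CC)(CC)CC)(C(C)C)CC[C@]2(C)[C@H](O[Si](C)(C)C)C=C(C)C1 | intermediate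
16 | (1S,4R,10R)-6-methoxy-4-(triethylsilyloxy)dauca-5,8-dien-10-ol | COC1=C2[C@](O[Si](CC)(CC)CC)(C(C)C)CC[C@]2(C)[C@H](O)C=C(C)C1 | intermediate (not isolated)
17 | (1S,4R,5R,10R)-10-hydroxy-4-(triethylsilyloxy)dauc-8-en-6-one (trans-fused) | O=C1CC(C)=C[C@@H](O)[C@@]2(C)CC[C@@](O[Si](CC)(CC)CC)(C(C)C)[C@H]12 | intermediate
18 | (1S,4R,5R,10R)-6-oxo-4-(triethylsilyloxy)dauc-8-en-10-yl acetate | O=C1CC(C)=C[C@@H](OC(C)=O)[C@@]2(C)CC[C@@](O[Si](CC)(CC)CC)(C(C)C)[C@H]12 | intermediate
19 | (1S,4R,5R,10R)-4-hydroxy-6-oxodauc-8-en-10-yl acetate | O=C1CC(C)=C[C@@H](OC(C)=O)[C@@]2(C)CC[C@@](O)(C(C)C)[C@H]12 | intermediate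
20 | (1S,4R,5S,6S,10R)-4,6-dihydroxydauc-8-en-10-yl acetate | O[C@H]1CC(C)=C[C@@H](OC(C)=O)[C@@]2(C)CC[C@@](O)(C(C)C)[C@H]12 | intermediate
21 | (1S,4R,5S,6S,10R)-10-acetoxy-4-hydroxydauc-8-en-6-yl 4-methoxybenzoate (CNP0256979.2) | COc1ccc(C(=O)O[C@H]2CC(C)=C[C@@H](OC(C)=O)[C@@]3(C)CC[C@@](O)(C(C)C)[C@H]23)cc1 | target

## Step count and least certain steps

Total: 13 steps. Longest linear sequence: 12 steps (steps 1–6 and 8–13); step 7 is the one-step side branch.

**Step 8 (key step).** The most likely failure is poor or reversed facial selectivity at C1 relative to C4. The argument for the needed face rests on a modest difference between two non-bonded contacts in the boat transition state and on equilibration of the cyclopropane isomers; if the cyclopropanation is stereochemically final, the bulky Cr(CO)5 group and not C8 decides the face. Lesser risks are closure of the zwitterion to a five-membered ring and incomplete isomerisation of trans-cyclopropanes. Fallback, moving from substrate control to reagent control through the carbene oxygen: the acyl chromate **10**, generated as in step 6, is treated with acetyl bromide at −40 °C to give the acetoxycarbene complex F1. F1 is treated in the same flask with 8-phenylmenthol (whichever enantiomer reinforces the required face) to give the 8-phenylmenthyloxy carbene complex F2. Reaction of F2 with **13** under the conditions of step 8 gives the 8-phenylmenthyl enol ether F3, and the conditions of step 9 then return to **17** with release of the auxiliary.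

**Step 9.** The most likely failure is protonation of C5 on the face away from the C10 oxygen, which would give the cis-fused ring junction; a second risk is loss of the C4 oxygen by ionisation of the allylic C4–O bond. Later correction by equilibration is not safe, because enolisation of the C6 ketone invites elimination of the β-oxygen and conjugation of the C8=C9 alkene. Fallback, building the proton donor into the molecule: **16**, isolated after the methanolysis stage, is acylated at O10 with Meldrum's acid (toluene, 70 °C) to the hydrogen malonate F4. In wet THF the carboxyl group of F4, held on the C10 face, delivers the proton to C5 intramolecularly (intramolecular general-acid catalysis of vinyl ether hydrolysis) and gives the keto hydrogen malonate F5. Decarboxylation of F5 (Cu2O cat., MeCN, 60 °C) leaves the acetate and returns to **18**, so that step 10 is not needed.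

**Step 3.** The most likely failure is loss of the wrong β-oxygen: under enamine conditions the C4 silyloxy group is β to the aldehyde just as the new aldol hydroxyl is, and it can be eliminated either before ring closure or in place of the hydroxyl. Fallback, separating addition from dehydration: **4** is cyclised at 0 °C (pyrrolidine–AcOH or proline, CH2Cl2) only as far as the aldol 2-hydroxy-5-isopropyl-2-methyl-5-(triethylsilyloxy)cyclopentane-1-carbaldehyde F6. F6 is then dehydrated with Martin sulfurane (CH2Cl2, 0 °C to rt), which activates only the free tertiary hydroxyl, and base-mediated migration of the alkene into conjugation where needed returns to **5**.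

**Step 6.** The most likely failure is slow acylation of the dianion by a carbonyl group flanked by a quaternary carbon and a substituted alkene carbon, so that electron transfer and reduction of the acid chloride take over. Fallback, the classical alkenyllithium entry: **5** undergoes Baeyer–Villiger oxidation (mCPBA, NaHCO3, CH2Cl2) to the enol formate F7, and methanolysis (K2CO3, MeOH) gives 2-isopropyl-5-methyl-2-(triethylsilyloxy)cyclopentanone F8. F8 is converted with KN(SiMe3)2 and PhNTf2 into the enol triflate F9 and this with (Me3Sn)2, Pd(PPh3)4 and LiCl into the alkenylstannane F10. Tin–lithium exchange with MeLi and addition to Cr(CO)6 (**8**) give the lithium acyl chromate F11, and methylation with Me3OBF4 returns to **11**.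

## Further compounds

F1 | step 8 | pentacarbonyl{acetoxy[(R)-5-isopropyl-2-methyl-5-(triethylsilyloxy)cyclopent-1-en-1-yl]methylidene}chromium | CC(=O)OC(=[Cr](=C=O)(=C=O)(=C=O)(=C=O)=C=O)C1=C(C)CC[C@@]1(O[Si](CC)(CC)CC)C(C)C
F2 | step 8 | pentacarbonyl{(8-phenylmenthyloxy)[(R)-5-isopropyl-2-methyl-5-(triethylsilyloxy)cyclopent-1-en-1-yl]methylidene}chromium (the structures of F2 and F3 do not show the hand of the auxiliary) | CC1CCC(C(C1)OC(=[Cr](=C=O)(=C=O)(=C=O)(=C=O)=C=O)C2=C(C)CC[C@@]2(O[Si](CC)(CC)CC)C(C)C)C(C)(C)c3ccccc3
F3 | step 8 | (1S,4R,10R)-6-(8-phenylmenthyloxy)-4-(triethylsilyloxy)-10-(trimethylsilyloxy)dauca-5,8-diene | CC1CCC(C(C1)OC2=C3[C@](O[Si](CC)(CC)CC)(C(C)C)CC[C@]3(C)[C@H](O[Si](C)(C)C)C=C(C)C2)C(C)(C)c4ccccc4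
F4 | step 9 | (1S,4R,10R)-6-methoxy-4-(triethylsilyloxy)dauca-5,8-dien-10-yl hydrogen malonate | COC1=C2[C@](O[Si](CC)(CC)CC)(C(C)C)CC[C@]2(C)[C@H](OC(=O)CC(=O)O)C=C(C)C1
F5 | step 9 | (1S,4R,5R,10R)-6-oxo-4-(triethylsilyloxy)dauc-8-en-10-yl hydrogen malonate | O=C1CC(C)=C[C@@H](OC(=O)CC(=O)O)[C@@]2(C)CC[C@@](O[Si](CC)(CC)CC)(C(C)C)[C@H]12
F6 | step 3 | (5R)-2-hydroxy-5-isopropyl-2-methyl-5-(triethylsilyloxy)cyclopentane-1-carbaldehyde (mixture at C1 and C2) | O=CC1C(C)(O)CC[C@@]1(O[Si](CC)(CC)CC)C(C)C
F7 | step 6 | (R)-5-isopropyl-2-methyl-5-(triethylsilyloxy)cyclopent-1-en-1-yl formate | O=COC1=C(C)CC[C@@]1(O[Si](CC)(CC)CC)C(C)C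
F8 | step 6 | (2R)-2-isopropyl-5-methyl-2-(triethylsilyloxy)cyclopentan-1-one (mixture at C5) | O=C1C(C)CC[C@@]1(O[Si](CC)(CC)CC)C(C)C
F9 | step 6 | (R)-5-isopropyl-2-methyl-5-(triethylsilyloxy)cyclopent-1-en-1-yl trifluoromethanesulfonate | O=S(=O)(OC1=C(C)CC[C@@]1(O[Si](CC)(CC)CC)C(C)C)C(F)(F)F
F10 | step 6 | (R)-triethyl{[1-isopropyl-3-methyl-2-(trimethylstannyl)cyclopent-2-en-1-yl]oxy}silane | C[Sn](C)(C)C1=C(C)CC[C@@]1(O[Si](CC)(CC)CC)C(C)C
F11 | step 6 | lithium pentacarbonyl[(R)-5-isopropyl-2-methyl-5-(triethylsilyloxy)cyclopent-1-ene-1-carbonyl]chromate | [Li+].[O-]C(=[Cr](=C=O)(=C=O)(=C=O)(=C=O)=C=O)C1=C(C)CC[C@@]1(O[Si](CC)(CC)CC)C(C)C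
A1 | alternative 1 | 6-(benzyloxymethyl)-2-diazo-3-isopropyl-6-methyl-3-(triethylsilyloxy)cyclohexan-1-one | O=C1C(=[N+]=[N-])[C@](O[Si](CC)(CC)CC)(C(C)C)CC[C@]1(C)COCc1ccccc1
A2 | alternative 1 | methyl 2-(benzyloxymethyl)-5-isopropyl-2-methyl-5-(triethylsilyloxy)cyclopentane-1-carboxylate | COC(=O)[C@H]1[C@](O[Si](CC)(CC)CC)(C(C)C)CC[C@]1(C)COCc1ccccc1
A3 | alternative 2 | 3-[(tert-butyldimethylsilyloxy)methyl]cyclopent-2-en-1-one | O=C1C=C(CO[Si](C)(C)C(C)(C)C)CC1
A4 | alternative 2 | (Z)-4-iodo-3-methylbut-3-enal | O=CC/C(C)=C\I
A5 | alternative 2 | 3-[(tert-butyldimethylsilyloxy)methyl]-2-[(Z)-1-hydroxy-4-iodo-3-methylbut-3-en-1-yl]-3-methylcyclopentan-1-one | O[C@@H](C/C(C)=C\I)[C@H]1C(=O)CC[C@]1(C)CO[Si](C)(C)C(C)(C)C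
A6 | alternative 3 | 5-isopropyl-2-[1-(4-methoxybenzyloxy)-3-methylbut-3-en-1-yl]-2-methyl-5-(triethylsilyloxy)cyclopentane-1-carbaldehyde | O=C[C@H]1[C@](O[Si](CC)(CC)CC)(C(C)C)CC[C@]1(C)[C@H](OCc2ccc(OC)cc2)CC(C)=C
A7 | alternative 3 | 10-(4-methoxybenzyloxy)-8-methylene-4-(triethylsilyloxy)daucan-6-ol | O[C@H]1CC(=C)C[C@@H](OCc3ccc(OC)cc3)[C@@]2(C)CC[C@@](O[Si](CC)(CC)CC)(C(C)C)[C@H]12
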